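**Retrosynthetic overview**

1. Numbering used (longipinane): ring A = C1(=O)–C2–C3(Me-15)–C4–C5–C11; cyclobutane ring D = C4–C5–C11–C10 (Me-14 on C10); seven-membered ring C = C5–C6–C7–C8–C9–C10–C11 (Me-13 and C12H2–O on C6).
2. Target 26 ⇐ 22 (Evans–Tishchenko: angelate on O-7, free 9-OH) ⇐ 20 (acetate; hydroxyl-directed C7 reduction) ⇐ enone 19 (cuprate brings Me-15) ⇐ tricyclic dione ketal 17.
3. Key disconnection: 17 ⇐ monocyclic acyl fluoride 15; one base-mediated cascade closes ring C through C7–C8 (Claisen acylation) and then ring D through C4–C10 (transannular alkylation of the diketone dianion).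
4. Enabling feature: in ring C the 1,3-dioxygenated triad C7–C8–C9 lies between the quaternary carbons C6 and C10, so the derived cycloheptane-1,3-dione has its only γ-hydrogen on C10, and C10 sits trans to the allylic C4–Cl across the cis C5–C11 bond of ring A.
5. 15 ⇐ cis-fused bicycle 5 (ring A plus temporary cyclohexene ring B = C5–C6–C7–C9–C10–C11, C8 being the methyl on C9) by cleaving C7–C9; 5 ⇐ Diels–Alder of quinone monoketal 4 with diene 3. Ring order: A and B together, B opened, then C, then D.

Key step: step 12

Remark: the facial sense of the chiral titanium Lewis acid in step 2 is assumed to be the one that gives 5 as drawn; if it proves opposite, the (S)-ligand is used.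

**Route**

Step 1
Reactants: 1 (E)-2-methylbut-2-enal; 2 5-(ethylsulfonyl)-1-phenyl-1H-tetrazole
Product: 3 (2E,4E)-3-methylhexa-2,4-diene
Conditions: KN(SiMe3)2, DME, −60 °C to rt; distillation
Reagents that add atoms: none
Why: Julia–Kocienski olefination, in which the phenyltetrazolyl sulfone with a potassium base in DME should form the new C6=C7 bond with E geometry while the existing E trisubstituted alkene is untouched.

Step 2
Reactants: 3 (2E,4E)-3-methylhexa-2,4-diene; 4 1,4-dioxaspiro[4.5]deca-6,9-dien-8-one
Product: 5 cis-fused Diels–Alder adduct (ring A enone ketal fused to ring B)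
Conditions: (R)-BINOL, TiCl2(OiPr)2 (20 mol %), 4 Å molecular sieves, CH2Cl2, 0 °C
Reagents that add atoms: none
Why: catalytic enantioselective Diels–Alder reaction of a quinone monoketal, in which the Lewis acid binds the C4 carbonyl, the more nucleophilic diene terminus C10 (next to the C9 methyl) bonds to the β-carbon C11, endo addition of the E,E-diene gives the cis C5–C11 fusion with H-5, H-6, H-10 and H-11 all cis, and the chiral ligand selects the enantiotopic face.

Step 3
Reactants: 5 cis-fused Diels–Alder adduct
Product: 6 allylic alcohol (C4–OH cis to the C5–C6 bond)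
Conditions: NaBH4, CeCl3·7H2O, MeOH, −78 °C
Reagents that add atoms: none
Why: Luche 1,2-reduction, with hydride adding to C4 from the convex face (that of the angular hydrogens) so that the hydroxyl ends cis to the C5–C6 bond.

Step 4
Reactants: 6 allylic alcohol
Product: 7 allylic chloride (C4–Cl trans to the C5–C6 and C11–C10 bonds)
Conditions: PPh3, hexachloroacetone, CH2Cl2, 0 °C
Reagents that add atoms: hexachloroacetone (ClC(Cl)(Cl)C(=O)C(Cl)(Cl)Cl)
Why: Appel-type chlorination, which with this reagent pair converts secondary allylic alcohols to chlorides by SN2 inversion without allylic transposition (attack at C2 is also blocked by the spiro-ketal), so the chloride ends trans to both ring-B arms.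

Step 5
Reactants: 7 allylic chloride
Product: 8 C7,C9-cis-diol
Conditions: OsO4 (2 mol %), N-methylmorpholine N-oxide, acetone/H2O, rt
Reagents that add atoms: N-methylmorpholine N-oxide (C[N+]1([O-])CCOCC1); water (O)
Why: Upjohn dihydroxylation, in which OsO4 should select the electron-rich trisubstituted ring-B alkene over the ring-A alkene (deactivated by the allylic chloride and the ketal) and add from the convex face; both new stereocentres are erased later.

Step 6
Reactants: 8 C7,C9-cis-diol
Product: 9 α-ketol (C7 ketone and C9 tertiary alcohol)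
Conditions: IBX (2-iodoxybenzoic acid), DMSO, rt
Reagents that add atoms: none
Why: IBX oxidation of the secondary alcohol of a 1,2-diol to the α-hydroxy ketone without C–C cleavage; the tertiary alcohol cannot be oxidised.

Step 7
Reactants: 9 α-ketol
Product: 10 bis(trimethylsilyl) derivative (C6=C7 silyl enol ether and C9 silyl ether)
Conditions: Me3SiOTf (2.5 equiv), Et3N, CH2Cl2, 0 °C to rt
Reagents that add atoms: trimethylsilyl trifluoromethanesulfonate (C[Si](C)(C)OS(=O)(=O)C(F)(F)F)
Why: soft enolisation and silylation, giving a single silyl enol ether because C6 carries the only α-hydrogen of the C7 ketone (C9 is fully substituted), with the tertiary alcohol capped at the same time.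

Step 8
Reactants: 10 bis(trimethylsilyl) derivative
Product: 12 C6-hydroxymethyl α-ketol, via trimethylsilyl ether 11 (not isolated)
Conditions: aq. HCHO, Yb(OTf)3 (10 mol %), THF/H2O, rt; then HCl (1 M), 0 °C
Reagents that add atoms: formaldehyde (C=O)
Why: Mukaiyama aldol reaction with aqueous formaldehyde under lanthanide triflate catalysis, in which the electrophile should approach C6 on the convex face (syn to H-5, anti to the C5–C4 bond) and so set the quaternary centre with CH2OH cis to H-5; the tertiary silyl ether is cleaved in the acidic work-up.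

Step 9
Reactants: 12 C6-hydroxymethyl α-ketol
Product: 13 C12 tert-butyldimethylsilyl ether
Conditions: tBuMe2SiCl, imidazole, DMF, 0 °C to rt
Reagents that add atoms: tert-butyldimethylsilyl chloride (CC(C)(C)[Si](C)(C)Cl)
Why: silylation of the primary alcohol; the tertiary alcohol does not react under these conditions.

Step 10
Reactants: 13 C12 tert-butyldimethylsilyl ether
Product: 14 keto acid (ring B opened between C7 and C9)
Conditions: NaIO4, THF/pH 7 buffer, rt
Reagents that add atoms: sodium periodate ([Na+].[O-]I(=O)(=O)=O)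
Why: periodate cleavage of an α-hydroxy ketone, in which the ketone carbon C7 becomes the carboxylic acid and the tertiary carbinol C9 the methyl ketone, so that the former C9 methyl becomes the future ring carbon C8.

Step 11
Reactants: 14 keto acid
Product: 15 acyl fluoride
Conditions: cyanuric fluoride, pyridine, CH2Cl2, −10 °C to rt
Reagents that add atoms: cyanuric fluoride (Fc1nc(F)nc(F)n1)
Why: acyl fluoride formation with cyanuric fluoride, giving an isolable α-quaternary acyl fluoride that tolerates the silyl ether and ketal yet acylates a lithium enolate at −78 °C.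

Step 12
Reactants: 15 acyl fluoride
Product: 17 12-silyloxy-15-norlongipin-2-ene-1,7,9-trione 1-ethylene ketal, via bicyclic 1,3-diketone 16 (not isolated)
Conditions: LiN(iPr)2 (3.5 equiv), THF, −78 °C (15 added to the base), then −78 to 0 °C; AcOH quench
Reagents that add atoms: none
Why: Proposed new method: kinetic deprotonation of the methyl ketone (C8) at −78 °C and immediate intramolecular Claisen acylation by the acyl fluoride (7-exo-trig, closing ring C and the C7–C8 bond) gives the enolate of cycloheptane-1,3-dione 16; further base removes its only γ-hydrogen (on C10, since C6 is quaternary) to give the diketone dianion, whose γ-carbon displaces the allylic chloride at C4 across the cis C5–C11 fusion (4-exo-tet, closing cyclobutane ring D and the C4–C10 bond). The closest known reaction types are the Claisen/Dieckmann acylation of ketone enolates by acyl halides, the γ-alkylation of 1,3-dicarbonyl dianions and the transannular keto-sulfonate alkylations that close bridged cyclobutanes; the one-pot sequence on this substrate class is new. C4 is set by SN2 inversion of the chloride, which stands trans to the C6 and C10 arms, and the quaternary C10 can only form with C9 on the side of C6 because C9 is already held in ring C. The order of events is secured by the acyl fluoride, which captures the C8 enolate at −78 °C before any alkylation can occur, and by the silyl ether, which leaves no oxygen nucleophile near C4. O-Alkylation of the dianion would give a bridgehead enol ether (excluded by Bredt's rule), SN2′ attack at C2 is blocked by the adjacent spiro-ketal carbon, and E2 is disfavoured because the only β-hydrogen (on C5) is syn to the chloride.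

Step 13
Reactants: 17 12-silyloxy-15-norlongipin-2-ene-1,7,9-trione 1-ethylene ketal
Product: 19 12-hydroxy-15-norlongipin-2-ene-1,7,9-trione, via hydroxy ketal 18 (not isolated)
Conditions: HCl (2 M aq.), THF, rt
Reagents that add atoms: water (O)
Why: acid hydrolysis, in which the primary silyl ether and then the dioxolane are cleaved and the liberated C1 ketone is conjugated with the C2=C3 alkene.

Step 14
Reactants: 19 12-hydroxy-15-norlongipin-2-ene-1,7,9-trione
Product: 20 12-hydroxylongipinane-1,7,9-trione
Conditions: Me2CuLi (5 equiv), Et2O, −78 to −40 °C; aq. NH4Cl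
Reagents that add atoms: lithium dimethylcuprate ([Li+].C[Cu-]C)
Why: Gilman conjugate addition, in which excess cuprate first deprotonates the 1,3-diketone and the alcohol and methyl then adds to C3 from the face opposite the C10 bridge (whose methyl C14 lies over the enone), giving the C3 configuration of the target.

Step 15
Reactants: 20 12-hydroxylongipinane-1,7,9-trione
Product: 21 7,12-dihydroxylongipinane-1,9-dione
Conditions: Me4NBH(OAc)3 (1.5 equiv), MeCN/AcOH, −30 °C
Reagents that add atoms: none
Why: Evans–Saksena hydroxyl-directed reduction, in which the C12 hydroxyl binds the borohydride and delivers hydride to the β-carbonyl C7 on the face of C12 (O-7 ends trans to C12); the resulting six-membered dialkoxyborate ties up both oxygens and should prevent a second delivery to C9, and the C1 ketone has no directing hydroxyl.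

Step 16
Reactants: 21 7,12-dihydroxylongipinane-1,9-dione
Product: 22 12-acetoxy-7-hydroxylongipinane-1,9-dione
Conditions: AcCl (1.05 equiv), 2,4,6-collidine, CH2Cl2, −78 °C
Reagents that add atoms: acetyl chloride (CC(Cl)=O)
Why: selective acetylation of the primary hydroxyl at low temperature; the neopentyl secondary C7 hydroxyl should react much more slowly.

Step 17
Reactants: 23 angelic acid
Product: 24 (Z)-2-methylbut-2-en-1-ol
Conditions: LiAlH4, Et2O, 0 °C
Reagents that add atoms: none
Why: LiAlH4 reduction of the unsaturated acid to the allylic alcohol, which leaves the Z trisubstituted alkene untouched.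

Step 18
Reactants: 24 (Z)-2-methylbut-2-en-1-ol
Product: 25 (Z)-2-methylbut-2-enal
Conditions: MnO2, CH2Cl2, 0 °C, dark; solution used at once
Reagents that add atoms: none
Why: MnO2 allylic oxidation under neutral heterogeneous conditions, which should preserve the Z geometry if the aldehyde is used immediately.

Step 19
Reactants: 22 12-acetoxy-7-hydroxylongipinane-1,9-dione; 25 (Z)-2-methylbut-2-enal
Product: 26 12-acetoxy-7-angeloyloxy-9-hydroxylongipinan-1-one (target)
Conditions: SmI2 (30 mol %), 25 (6 equiv), THF, −10 °C, dark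
Reagents that add atoms: none
Why: Evans–Tishchenko reaction, in which the C7 hydroxyl forms a hemiacetal with the aldehyde and a six-membered transition state bridged by trivalent samarium transfers its hydride to C9 on the face of O-7, giving the 1,3-anti diol with the acyl group left on O-7 as the angelate and the C9 hydroxyl free.

**Compound list**

1 | (E)-2-methylbut-2-enal (tiglic aldehyde) | C/C=C(\C)C=O | starting material
2 | 5-(ethylsulfonyl)-1-phenyl-1H-tetrazole | CCS(=O)(=O)c1nnnn1-c1ccccc1 | starting material
3 | (2E,4E)-3-methylhexa-2,4-diene | C/C=C(C)/C=C/C | intermediate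
4 | 1,4-dioxaspiro[4.5]deca-6,9-dien-8-one (p-benzoquinone mono-ethylene ketal) | O=C1C=CC2(OCCO2)C=C1 | starting material
5 | cis-fused Diels–Alder adduct: 4,4-(ethylenedioxy)-5,6,8-trimethyl-4a,5,8,8a-tetrahydronaphthalen-1(4H)-one, H-4a/H-5/H-8/H-8a all cis (ring A: C4=O, C2=C3, C1 ketal; ring B: C6H(Me)–C7=C9(Me)–C10H(Me)) | O=C1C=CC2(OCCO2)[C@@H]3[C@H]1[C@H](C)C=C(C)[C@@H]3C | intermediate
6 | allylic alcohol: the C4 alcohol of 5, hydroxyl cis to the C5–C6 bond | O[C@H]1C=CC2(OCCO2)[C@@H]3[C@H]1[C@H](C)C=C(C)[C@@H]3C | intermediate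
7 | allylic chloride: C4–Cl trans to the C5–C6 and C11–C10 bonds | Cl[C@@H]1C=CC2(OCCO2)[C@@H]3[C@H]1[C@H](C)C=C(C)[C@@H]3C | intermediate
8 | C7,C9-cis-diol of 7 (both hydroxyls on the face of the angular hydrogens) | Cl[C@@H]1C=CC2(OCCO2)[C@@H]3[C@H]1[C@H](C)[C@@H](O)[C@](O)(C)[C@@H]3C | intermediate
9 | α-ketol: C7 ketone, C9 tertiary alcohol | Cl[C@@H]1C=CC2(OCCO2)[C@@H]3[C@H]1[C@H](C)C(=O)[C@](O)(C)[C@@H]3C | intermediate
10 | bis(trimethylsilyl) derivative: C6=C7 silyl enol ether and C9 silyl ether | Cl[C@@H]1C=CC2(OCCO2)[C@@H]3[C@H]1C(C)=C(O[Si](C)(C)C)[C@](O[Si](C)(C)C)(C)[C@@H]3C | intermediate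
11 | C6-hydroxymethyl C7-ketone with C9 trimethylsilyl ether | Cl[C@@H]1C=CC2(OCCO2)[C@@H]3[C@H]1[C@@](C)(CO)C(=O)[C@](O[Si](C)(C)C)(C)[C@@H]3C | intermediate
12 | C6-hydroxymethyl α-ketol (at C6: methyl cis to the C5–C4 bond, CH2OH cis to H-5) | Cl[C@@H]1C=CC2(OCCO2)[C@@H]3[C@H]1[C@@](C)(CO)C(=O)[C@](O)(C)[C@@H]3C | intermediate
13 | C12 tert-butyldimethylsilyl ether of 12 | Cl[C@@H]1C=CC2(OCCO2)[C@@H]3[C@H]1[C@@](C)(CO[Si](C)(C)C(C)(C)C)C(=O)[C@](O)(C)[C@@H]3C | intermediate
14 | keto acid: 3-[(tert-butyldimethylsilyl)oxy]-2-[8-chloro-10-(3-oxobutan-2-yl)-1,4-dioxaspiro[4.5]dec-6-en-9-yl]-2-methylpropanoic acid (side chains cis, chloride trans to both) | CC(=O)[C@H](C)[C@@H]1C2(OCCO2)C=C[C@@H](Cl)[C@@H]1[C@@](C)(CO[Si](C)(C)C(C)(C)C)C(O)=O | intermediate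
15 | acyl fluoride of 14 | CC(=O)[C@H](C)[C@@H]1C2(OCCO2)C=C[C@@H](Cl)[C@@H]1[C@@](C)(CO[Si](C)(C)C(C)(C)C)C(F)=O | intermediate
16 | cis-fused bicyclic chloro 1,3-diketone (rings A and C; C7=O, C9=O, C10–H, C4–Cl) | O=C1CC(=O)[C@H](C)[C@@H]2C3(OCCO3)C=C[C@@H](Cl)[C@@H]2[C@@]1(C)CO[Si](C)(C)C(C)(C)C | intermediate
17 | 12-[(tert-butyldimethylsilyl)oxy]-15-norlongipin-2-ene-1,7,9-trione 1-ethylene ketal | O=C1CC(=O)[C@]2(C)[C@@H]3[C@@H]([C@H]2C4(OCCO4)C=C3)[C@@]1(C)CO[Si](C)(C)C(C)(C)C | intermediate
18 | 12-hydroxy-15-norlongipin-2-ene-1,7,9-trione 1-ethylene ketal | O=C1CC(=O)[C@]2(C)[C@@H]3[C@@H]([C@H]2C4(OCCO4)C=C3)[C@@]1(C)CO | intermediate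
19 | 12-hydroxy-15-norlongipin-2-ene-1,7,9-trione | O=C1CC(=O)[C@]2(C)[C@@H]3[C@@H]([C@H]2C(=O)C=C3)[C@@]1(C)CO | intermediate
20 | 12-hydroxylongipinane-1,7,9-trione (Me-15 anti to the C10 bridge) | O=C1CC(=O)[C@]2(C)[C@@H]3[C@@H]([C@H]2C(=O)C[C@H]3C)[C@@]1(C)CO | intermediate
21 | 7,12-dihydroxylongipinane-1,9-dione (7-OH trans to C12) | O[C@@H]1CC(=O)[C@]2(C)[C@@H]3[C@@H]([C@H]2C(=O)C[C@H]3C)[C@@]1(C)CO | intermediate
22 | 12-acetoxy-7-hydroxylongipinane-1,9-dione | O[C@@H]1CC(=O)[C@]2(C)[C@@H]3[C@@H]([C@H]2C(=O)C[C@H]3C)[C@@]1(C)COC(C)=O | intermediate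
23 | angelic acid, (Z)-2-methylbut-2-enoic acid | C/C=C(/C)C(O)=O | starting material
24 | (Z)-2-methylbut-2-en-1-ol | C/C=C(/C)CO | intermediate
25 | (Z)-2-methylbut-2-enal (angelic aldehyde) | C/C=C(/C)C=O | intermediate
26 | 12-acetoxy-7-angeloyloxy-9-hydroxylongipinan-1-one (CNP0212099.1) | C/C=C(/C)C(=O)O[C@@H]1C[C@@H](O)[C@]2(C)[C@@H]3[C@@H]([C@H]2C(=O)C[C@H]3C)[C@@]1(C)COC(C)=O | target

**Totals and risks**

Total step count: 19. Longest linear sequence: 17 steps (steps 1–16 and 19, from 1 or 2 to 26).

Steps most likely to fail: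

1. Step 12 (the proposed new method). The γ-deprotonation may be incomplete, so that the mono-enolate alkylates through C8. The amide base may also attack the acyl fluoride, or the chloride may be lost by substitution before the dianion forms. Fallback: from 15, LiN(SiMe3)2 (2.2 equiv, THF, −78 °C) stops at the Claisen stage and 16 is isolated. O-Methylation (Me3SiCHN2, MeOH/toluene) gives the 7-methoxy enone F1; its 9-methoxy regioisomer is hydrolysed back to 16 and recycled. LiN(iPr)2 (THF, −78 to 0 °C) then forms the kinetic α′-enolate at C10 (Stork–Danheiser alkylation), which closes the cyclobutane by the same transannular displacement to give the tricyclic 7-methoxy enone F2. HCl (2 M aq.)/THF hydrolyses the enol ether, silyl ether and ketal together, and the route is rejoined at 19.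

2. Step 19. The Z-enal may isomerise to the E-enal under the trivalent samarium alkoxide (giving the tiglate), or ring C may open by retro-aldol cleavage before hydride transfer. Fallback: from 22, Evans–Saksena reduction (Me4NBH(OAc)3, MeCN/AcOH) gives the 7,9-anti diol F5. The C9 hydroxyl, which sits next to the tied-back cyclobutane carbon and should be the less hindered of the two, is silylated (Et3SiOTf, 2,6-lutidine, −78 °C) to the 9-O-triethylsilyl ether F6. Yamaguchi esterification with angelic acid 23 (2,4,6-trichlorobenzoyl chloride, Et3N; then toluene, 80 °C) gives the silylated angelate F7, and HF·pyridine rejoins the route at 26.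

3. Step 8. Facial selectivity at C6 may be poor (attack on the concave face), or the hindered tetrasubstituted enol ether may react sluggishly. Fallback: from 9, the tertiary hydroxyl is silylated with (bromomethyl)chlorodimethylsilane (imidazole, DMF) to the bromomethylsilyl ether F3. LiN(SiMe3)2 (THF, −78 to 0 °C) closes the six-membered cyclic siloxane F4 by intramolecular enolate alkylation, which can only deliver the carbon to the face of C6 that carries the C9 oxygen (the required face). Tamao oxidation (KF, KHCO3, H2O2, THF/MeOH) rejoins the route at 12.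

Further compounds
F1 | step 12 | 7-methoxy enone (vinylogous methyl ester of 16) | COC1=CC(=O)[C@H](C)[C@@H]2C3(OCCO3)C=C[C@@H](Cl)[C@@H]2[C@@]1(C)CO[Si](C)(C)C(C)(C)C
F2 | step 12 | tricyclic 7-methoxy enone (vinylogous methyl ester of 17) | COC1=CC(=O)[C@]2(C)[C@@H]3[C@@H]([C@H]2C4(OCCO4)C=C3)[C@@]1(C)CO[Si](C)(C)C(C)(C)C
F3 | step 8 | (bromomethyl)dimethylsilyl ether of α-ketol 9 | Cl[C@@H]1C=CC2(OCCO2)[C@@H]3[C@H]1[C@H](C)C(=O)[C@](O[Si](C)(C)CBr)(C)[C@@H]3C
F4 | step 8 | cyclic siloxane (C6–CH2–SiMe2–O–C9 bridge) | Cl[C@@H]1C=CC2(OCCO2)[C@@H]3[C@H]1[C@@]4(C)C[Si](C)(C)O[C@](C)(C4=O)[C@@H]3C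
F5 | step 19 | 12-acetoxy-7,9-dihydroxylongipinan-1-one (7,9-anti diol) | O[C@@H]1C[C@@H](O)[C@]2(C)[C@@H]3[C@@H]([C@H]2C(=O)C[C@H]3C)[C@@]1(C)COC(C)=O
F6 | step 19 | 9-O-triethylsilyl ether of F5 | O[C@@H]1C[C@@H](O[Si](CC)(CC)CC)[C@]2(C)[C@@H]3[C@@H]([C@H]2C(=O)C[C@H]3C)[C@@]1(C)COC(C)=O
F7 | step 19 | 9-O-triethylsilyl ether of 26 | C/C=C(/C)C(=O)O[C@@H]1C[C@@H](O[Si](CC)(CC)CC)[C@]2(C)[C@@H]3[C@@H]([C@H]2C(=O)C[C@H]3C)[C@@]1(C)COC(C)=O
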